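**Plan**
- Retrosynthesis: the isopropenyl group is cut back (C=CH2, then C–CH3) to a lactone carbonyl on C2'. The C8–C1' bond is cut together with the O7–acyl ring, then the O7 ester, the C8 prenyl group, the chromanone bonds O1–C2 and C4–C4a, and last the side-chain C–H and the coumarin bonds to phloroglucinol.
- Enabling feature (chromanone numbering O1, C2–C4, C4a, C5–C8, C8a; C1' is the CH2 on C8, C2' the next chain carbon): quaternary C8 is ortho to O7 and para to O5, and C2' is 1,3 to C8. A six-membered lactone O7–CO–C2'–C1'–C8 can therefore form by conjugate addition of the O5 phenoxide through C8 to an acrylate on O7.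
- Forward order of rings: coumarin lactone (Pechmann, temporary, carries the side chain), then the chromanone ring, then the δ-lactone in the key step, which is opened and turned into the isopropenyl group. The acrylic acid 19 is made separately and joined in step 12.
- Stereochemistry: the side-chain centre (S) comes from a copper hydride conjugate reduction; C2 (R) and cis C3 (S) from a quinine-catalysed oxa-Michael addition; C8 (R) from a chiral ammonium ion pair; C2' (R) from the lactone ring, where the chain lies pseudo-equatorial.

Key step: step 13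

Assumption: the sense of induction of the ligand, the alkaloid and the ammonium salt in steps 3, 5 and 13 is assigned by analogy; if a step delivers the mirror-image centre, the enantiomeric ligand, quinidine or the cinchoninium salt is used instead.

**Route**

Step 1
Reactants: 1 phloroglucinol; 2 ethyl 3-oxohexanoate
Product: 3 5,7-dihydroxy-4-propylcoumarin
Conditions: conc. H2SO4, 0 °C → rt
Reagents that add atoms: none
Why: Pechmann condensation (transesterification, ring closure of the ketone onto the ortho carbon, dehydration); the threefold symmetry of 1 allows only one coumarin.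

Step 2
Reactants: 3
Product: 4 5,7-bis(tert-butyldimethylsilyloxy)-4-propylcoumarin
Conditions: TBSCl (2.5 equiv), imidazole, DMF, rt
Reagents that add atoms: tert-butyldimethylsilyl chloride, CC(C)(C)[Si](C)(C)Cl
Why: Routine silyl ether formation on both phenols, which would otherwise consume hydrosilane and, as phenoxides, deactivate the enoate toward hydride in step 3.

Step 3
Reactants: 4
Product: 6 (4S)-5,7-dihydroxy-4-propylchroman-2-one, via bis-silyl dihydrocoumarin 5 (not isolated)
Conditions: Cu(OAc)2·H2O (5 mol%), (R)-5,5'-bis[di(3,5-di-tert-butyl-4-methoxyphenyl)phosphino]-4,4'-bi-1,3-benzodioxole (5 mol%), (EtO)2MeSiH, t-BuOH, PhMe, rt; then HF·pyridine, THF, 0 °C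
Reagents that add atoms: none
Why: Copper hydride asymmetric conjugate reduction of a β,β-disubstituted unsaturated lactone, a known reaction of coumarins: the ligand-bound hydride should add to one face of C4 and set the (S) centre, t-BuOH releases the lactone from copper, and fluoride then removes both silyl groups without touching the aryl ester.

Step 4
Reactants: 6; 7 tigloyl chloride [(E)-2-methylbut-2-enoyl chloride]
Product: 8 (4S)-5,7-dihydroxy-8-[(E)-2-methylbut-2-enoyl]-4-propylchroman-2-one
Conditions: AlCl3 (4 equiv), PhNO2–ClCH2CH2Cl, 0 °C → rt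
Reagents that add atoms: none
Why: Friedel–Crafts acylation: C8 is ortho to the 7-hydroxyl and para to the 5-hydroxyl (the resorcinol 4-position) whereas C6 lies between the two hydroxyls, so the acylium ion should attack C8 as it does in the parent coumarin, and the low temperature keeps the enone from closing without control.

Step 5
Reactants: 8
Product: 9 (4S,8R,9S)-5-hydroxy-8,9-dimethyl-4-propyl-3,4,8,9-tetrahydro-2H,10H-pyrano[2,3-f]chromene-2,10-dione (dihydrocoumarin fused at O7/C8 to a cis-2,3-dimethylchroman-4-one ring)
Conditions: (−)-quinine (C20H24N2O2, 10 mol%), PhCl, 15 °C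
Reagents that add atoms: none
Why: Cinchona-alkaloid-catalysed intramolecular oxa-Michael addition of an o-tigloylphenol: only the 7-hydroxyl flanks the enone (the other ortho oxygen is held in the lactone), the alkaloid selects the face of the β-carbon to give the O–CH(CH3) centre (R), and kinetic protonation of the enol from the face away from that methyl group gives the cis α-methyl centre (S).

Step 6
Reactants: 9; 10 3-chloro-3-methylbut-1-yne
Product: 11 (4S,8R,9S)-8,9-dimethyl-5-(2-methylbut-3-yn-2-yloxy)-4-propyl-3,4,8,9-tetrahydro-2H,10H-pyrano[2,3-f]chromene-2,10-dione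
Conditions: CuCl2·2H2O (1 mol%), DBU, MeCN, 0 °C
Reagents that add atoms: none
Why: Copper-catalysed O-alkylation of a phenol with a tertiary propargylic chloride, the standard entry to aryl 1,1-dimethylpropargyl ethers; only one hydroxyl is free and the buffered DBU–phenol pair is too weak a base to enolise the α-methyl centre.

Step 7
Reactants: 11
Product: 13 (4S,8R,9S)-5-hydroxy-8,9-dimethyl-6-(3-methylbut-2-enyl)-4-propyl-3,4,8,9-tetrahydro-2H,10H-pyrano[2,3-f]chromene-2,10-dione, via 1,1-dimethylallyl ether 12 (not isolated)
Conditions: H2 (1 atm), Pd on CaCO3 poisoned with Pb(OAc)2, quinoline, EtOAc, rt; filter; then o-xylene, 130 °C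
Reagents that add atoms: none
Why: Semihydrogenation over poisoned palladium stops at the 1,1-dimethylallyl ether, which on heating undergoes the aromatic Claisen rearrangement to the only free ortho carbon and so delivers a normal prenyl group without base and without the O/C ambiguity of direct alkylation.

Step 8
Reactants: 13
Product: 14 methyl (3S)-3-[(2R,3S)-5,7-dihydroxy-2,3-dimethyl-8-(3-methylbut-2-enyl)-4-oxochroman-6-yl]hexanoate
Conditions: NaOMe (2.2 equiv), MeOH, −10 °C; then AcOH
Reagents that add atoms: sodium methoxide, C[O-].[Na+]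
Why: Transesterification of the aryl ester (lactone methanolysis): methoxide opens the activated dihydrocoumarin in the cold, and the liberated phenoxide, chelated to the chromanone carbonyl, drives the opening and keeps C3 from enolising.

Step 9
Reactants: 15 diethyl malonate; 16 4-bromo-2-methylbut-1-ene
Product: 17 diethyl 2-(3-methylbut-3-enyl)malonate
Conditions: 15 (2 equiv), NaH, THF–DMF, 0 °C; then 16, 60 °C
Reagents that add atoms: none
Why: Malonic ester alkylation (SN2) of the sodium enolate with the primary homoallylic bromide; excess malonate suppresses dialkylation.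

Step 10
Reactants: 17
Product: 18 2-(3-methylbut-3-enyl)malonic acid
Conditions: KOH, EtOH–H2O, rt; then HCl, 0 °C
Reagents that add atoms: potassium hydroxide, [K+].[OH-]
Why: Saponification of both esters and cold acidification should give the malonic acid without decarboxylation.

Step 11
Reactants: 18
Product: 19 5-methyl-2-methylidenehex-5-enoic acid [2-(3-methylbut-3-enyl)acrylic acid]
Conditions: (CH2O)n, Et2NH, EtOAc, reflux
Reagents that add atoms: formaldehyde (as paraformaldehyde), C=O
Why: Mannich methylenation with decarboxylation, the classical route from 2-alkylmalonic acids to 2-alkylacrylic acids: the Mannich base loses CO2 and the amine to give the 1,1-disubstituted alkene.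

Step 12
Reactants: 14; 19
Product: 20 methyl (3S)-3-[(2R,3S)-5-hydroxy-2,3-dimethyl-8-(3-methylbut-2-enyl)-7-(5-methyl-2-methylidenehex-5-enoyloxy)-4-oxochroman-6-yl]hexanoate
Conditions: 19 (1.3 equiv), N,N'-diisopropylcarbodiimide, 4-(dimethylamino)pyridine (10 mol%), CH2Cl2, −10 → 0 °C
Reagents that add atoms: none
Why: Steglich esterification: the acylpyridinium ion should acylate the 7-hydroxyl, which is the more acidic (para to the ketone) and the only one not locked in a hydrogen bond to C4=O, and without a stoichiometric base the C5 phenol stays protonated so that ring closure does not start early.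

Step 13
Reactants: 20
Product: 21 dearomatised tricyclic enol δ-lactone: (2R,3S)-2,3-dimethylchromane-4,5-dione core with C4a=C8a and C6=C7, quaternary C8 (R) bearing prenyl and C1'H2, lactone O7–C(=O)–C2'–C1'–C8 with C2' (R) carrying the 3-methylbut-3-enyl chain, C6 bearing (S)-CH(propyl)CH2CO2CH3
Conditions: N-(9-anthracenylmethyl)-O-allylcinchonidinium bromide (10 mol%), Cs2CO3 (20 mol%), PhMe–CH2Cl2, −20 → 0 °C; then AcOH
Reagents that add atoms: none
Why: Proposed new method: the C5 phenoxide, whose charge is relayed to the para carbon C8, adds to the β-carbon of the O7 2-alkylacrylate and the resulting lactone enolate is protonated at C2' by the next phenol, so the base is needed only in catalytic amount; the closest known reactions are the ion-pair-catalysed dearomative conjugate additions of acylphloroglucinols to enals and the intramolecular dearomative Michael additions of phenols to tethered acceptors. The δ-lactone (C7, O7, CO, C2', C1', C8) closes in the 6-endo-trig mode, a ring size already reached in the acid-mediated closure of aryl acrylates to dihydrocoumarins. C8 is set by the chiral ammonium cation, which is paired with the chelated C4=O/C5–O unit and should shield one face of the flat ring, the existing centres being too remote to help. C2' is set inside the half-chair lactone, where the chain is pseudo-equatorial and anti to the pseudo-axial prenyl group in the required (R) epimer, and the basic medium should let the epimers settle through the enolate, which is reprotonated faster than it fragments. The step needs attack through C8 and not through C6, the other carbon ortho to O7, and no loss of the aryl ester: C8 carries a primary prenyl group while C6 carries a branched chain, attack at C8 gives the cross-conjugated dienone stabilised by O1 and O7, the quaternary adduct cannot rearomatise by tautomerisation, and the anhydrous solid base keeps hydroxide away from the ester.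

Step 14
Reactants: 21
Product: 22 methyl (3S)-3-{(2R,3S,8R)-5-hydroxy-8-[(2R)-2-[methoxy(methyl)carbamoyl]-5-methylhex-5-enyl]-2,3-dimethyl-8-(3-methylbut-2-enyl)-4,7-dioxo-3,4,7,8-tetrahydro-2H-chromen-6-yl}hexanoate
Conditions: MeNH(OMe)·HCl (1.3 equiv), iPrMgCl (2.6 equiv), THF, −40 °C; aq. NH4Cl
Reagents that add atoms: N,O-dimethylhydroxylamine hydrochloride, CNOC.Cl
Why: Aminolysis of an activated ester with the chloromagnesium amide (Weinreb amide formation): the enol lactone is a vinylogous anhydride whose leaving group is the stabilised triketone enolate, so it should react at −40 °C while the methyl ester does not, and C2' is not touched.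

Step 15
Reactants: 22
Product: 23 (3S)-3-{(2R,3S,8R)-5-hydroxy-8-[(2R)-2-[methoxy(methyl)carbamoyl]-5-methylhex-5-enyl]-2,3-dimethyl-8-(3-methylbut-2-enyl)-4,7-dioxo-3,4,7,8-tetrahydro-2H-chromen-6-yl}hexanoic acid
Conditions: LiOH·H2O (5 equiv), THF–MeOH–H2O, rt; 1 M HCl to pH 3, 0 °C
Reagents that add atoms: lithium hydroxide, [Li+].[OH-]
Why: Saponification of the methyl ester; the N-methoxy-N-methylamide is inert to LiOH at room temperature and the ring is protected as its delocalised enolate, and the carboxylate formed will later resist the Grignard reagent where a methyl ester would not.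

Step 16
Reactants: 23
Product: 24 (3S)-3-{(2R,3S,8R)-8-[(2R)-2-acetyl-5-methylhex-5-enyl]-5-hydroxy-2,3-dimethyl-8-(3-methylbut-2-enyl)-4,7-dioxo-3,4,7,8-tetrahydro-2H-chromen-6-yl}hexanoic acid
Conditions: MeMgBr (5 equiv), THF, −20 → 0 °C; aq. NH4Cl
Reagents that add atoms: methylmagnesium bromide, C[Mg]Br
Why: Weinreb ketone synthesis: after deprotonation of the acid and the enol, MeMgBr adds once to the amide to give a chelated tetrahedral intermediate that collapses to the methyl ketone only on work-up, so over-addition and enolisation at C2' are avoided, and the carboxylate and the ring enolate are inert.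

Step 17
Reactants: 24
Product: 25 (3S)-3-{(2R,3S,8R)-5-hydroxy-2,3-dimethyl-8-(3-methylbut-2-enyl)-8-[(2R)-5-methyl-2-(prop-1-en-2-yl)hex-5-enyl]-4,7-dioxo-3,4,7,8-tetrahydro-2H-chromen-6-yl}hexanoic acid (CNP0294320.1)
Conditions: Ph3PCH3Br (6 equiv), KHMDS (5.5 equiv), THF, 0 °C; then 24, 0 °C → rt; aq. NaH2PO4
Reagents that add atoms: methyltriphenylphosphonium bromide, C[P+](c1ccccc1)(c1ccccc1)c1ccccc1.[Br-]
Why: Wittig methylenation of the methyl ketone by excess ylide (two equivalents serve as base for the acid and the enol), the anionic ring carbonyls being unreactive; the slight deficit of KHMDS leaves no free amide base, which should limit enolisation at C2'.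

**Compound list**
1 | phloroglucinol | Oc1cc(O)cc(O)c1 | starting material
2 | ethyl 3-oxohexanoate | CCCC(=O)CC(=O)OCC | starting material
3 | 5,7-dihydroxy-4-propylcoumarin | CCCc1cc(=O)oc2cc(O)cc(O)c12 | intermediate
4 | 5,7-bis(tert-butyldimethylsilyloxy)-4-propylcoumarin | CCCc1cc(=O)oc2cc(O[Si](C)(C)C(C)(C)C)cc(O[Si](C)(C)C(C)(C)C)c12 | intermediate
5 | (4S)-5,7-bis(tert-butyldimethylsilyloxy)-4-propylchroman-2-one | CCC[C@H]1CC(=O)Oc2cc(O[Si](C)(C)C(C)(C)C)cc(O[Si](C)(C)C(C)(C)C)c21 | intermediate
6 | (4S)-5,7-dihydroxy-4-propylchroman-2-one | CCC[C@H]1CC(=O)Oc2cc(O)cc(O)c21 | intermediate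
7 | tigloyl chloride | C/C=C(\C)C(=O)Cl | starting material
8 | (4S)-5,7-dihydroxy-8-[(E)-2-methylbut-2-enoyl]-4-propylchroman-2-one | CCC[C@H]1CC(=O)Oc2c(C(=O)/C(C)=C/C)c(O)cc(O)c21 | intermediate
9 | (4S,8R,9S)-5-hydroxy-8,9-dimethyl-4-propyl-3,4,8,9-tetrahydro-2H,10H-pyrano[2,3-f]chromene-2,10-dione | CCC[C@H]1CC(=O)Oc2c3C(=O)[C@@H](C)[C@@H](C)Oc3cc(O)c21 | intermediate
10 | 3-chloro-3-methylbut-1-yne | CC(C)(Cl)C#C | starting material
11 | 5-(2-methylbut-3-yn-2-yl) ether of 9 | CCC[C@H]1CC(=O)Oc2c3C(=O)[C@@H](C)[C@@H](C)Oc3cc(OC(C)(C)C#C)c21 | intermediate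
12 | 5-(2-methylbut-3-en-2-yl) ether of 9 | CCC[C@H]1CC(=O)Oc2c3C(=O)[C@@H](C)[C@@H](C)Oc3cc(OC(C)(C)C=C)c21 | intermediate
13 | 6-(3-methylbut-2-enyl) derivative of 9 | CCC[C@H]1CC(=O)Oc2c3C(=O)[C@@H](C)[C@@H](C)Oc3c(CC=C(C)C)c(O)c21 | intermediate
14 | methyl (3S)-3-[(2R,3S)-5,7-dihydroxy-2,3-dimethyl-8-(3-methylbut-2-enyl)-4-oxochroman-6-yl]hexanoate | Oc1c(CC=C(C)C)c2O[C@H](C)[C@H](C)C(=O)c2c(O)c1[C@@H](CCC)CC(=O)OC | intermediate
15 | diethyl malonate | CCOC(=O)CC(=O)OCC | starting material
16 | 4-bromo-2-methylbut-1-ene | C=C(C)CCBr | starting material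
17 | diethyl 2-(3-methylbut-3-enyl)malonate | C=C(C)CCC(C(=O)OCC)C(=O)OCC | intermediate
18 | 2-(3-methylbut-3-enyl)malonic acid | C=C(C)CCC(C(=O)O)C(=O)O | intermediate
19 | 5-methyl-2-methylidenehex-5-enoic acid | C=C(C)CCC(=C)C(=O)O | intermediate
20 | O7 5-methyl-2-methylidenehex-5-enoate of 14 | C=C(C)CCC(=C)C(=O)Oc1c(CC=C(C)C)c2O[C@H](C)[C@H](C)C(=O)c2c(O)c1[C@@H](CCC)CC(=O)OC | intermediate
21 | dearomatised tricyclic enol δ-lactone, C8 (R), C2' (R) | C=C(C)CC[C@H](C[C@@]1(CC=C(C)C)C(O4)=C([C@@H](CCC)CC(=O)OC)C(=O)C2=C1O[C@H](C)[C@H](C)C2=O)C4=O | intermediate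
22 | N-methoxy-N-methylamide methyl ester | C=C(C)CC[C@H](C[C@@]1(CC=C(C)C)C(=O)C([C@@H](CCC)CC(=O)OC)=C(O)C2=C1O[C@H](C)[C@H](C)C2=O)C(=O)N(C)OC | intermediate
23 | N-methoxy-N-methylamide acid | C=C(C)CC[C@H](C[C@@]1(CC=C(C)C)C(=O)C([C@@H](CCC)CC(=O)O)=C(O)C2=C1O[C@H](C)[C@H](C)C2=O)C(=O)N(C)OC | intermediate
24 | methyl ketone acid | C=C(C)CC[C@H](C[C@@]1(CC=C(C)C)C(=O)C([C@@H](CCC)CC(=O)O)=C(O)C2=C1O[C@H](C)[C@H](C)C2=O)C(C)=O | intermediate
25 | CNP0294320.1 | C=C(C)CC[C@H](C[C@@]1(CC=C(C)C)C(=O)C([C@@H](CCC)CC(=O)O)=C(O)C2=C1O[C@H](C)[C@H](C)C2=O)C(=C)C | target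

**Count and risks**
Total steps: 17. Longest linear sequence: 14 (steps 1–8 and 12–17); steps 9–11 make acid 19 for the coupling in step 12.

Steps most likely to fail:

1. Step 13. The ring closure may stall because a 2-alkylacrylate is a weak acceptor, the base may cleave the aryl ester, the ion pair may select the C8 face poorly, or attack may divert to C6. The fallback sets out from 14 and 19 and returns at 24. Acid 19 is coupled with N,O-dimethylhydroxylamine hydrochloride and a carbodiimide to N-methoxy-N,5-dimethyl-2-methylidenehex-5-enamide F1, and MeMgBr converts this into the enone 6-methyl-3-methylidenehept-6-en-2-one F2. The bis-phenoxide of 14 is then added through C8 to F2 in an intermolecular dearomative Michael addition of the kind known for acylphloroglucinols with enones and enals (Cs2CO3 with the same cinchonidinium salt for the C8 face). This gives the methyl ketone methyl ester F3; its C2' epimers, formed here without the lactone relay, are separated by chromatography, and LiOH hydrolysis of the ester gives 24.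

2. Step 3. Hydride transfer to the hindered, electron-rich β,β-disubstituted enoate may be slow or incomplete, or facial selectivity may be low. The fallback sets out from 3 and returns at 6: hydrogenation over Pd/C (H2, AcOH–EtOAc) gives racemic 5,7-dihydroxy-4-propylchroman-2-one F4, which is resolved by preparative chromatography on a chiral stationary phase, the (S) enantiomer being 6.

3. Step 17. The ylide may enolise the methyl ketone with loss of configuration at C2', or methylenation of the polyanion may remain incomplete. The fallback sets out from 24 and returns at 25: Me3SiCH2MgCl with anhydrous CeCl3 adds to the ketone without enolising it and gives the β-hydroxysilane F5 (the configuration of the new carbinol centre does not matter), and Peterson elimination with KH in THF gives 25.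

**Further compounds**
F1 | step 13 | N-methoxy-N,5-dimethyl-2-methylidenehex-5-enamide | C=C(C)CCC(=C)C(=O)N(C)OC
F2 | step 13 | 6-methyl-3-methylidenehept-6-en-2-one | C=C(C)CCC(=C)C(C)=O
F3 | step 13 | methyl ester of 24 | C=C(C)CC[C@H](C[C@@]1(CC=C(C)C)C(=O)C([C@@H](CCC)CC(=O)OC)=C(O)C2=C1O[C@H](C)[C@H](C)C2=O)C(C)=O
F4 | step 3 | racemic 5,7-dihydroxy-4-propylchroman-2-one | CCCC1CC(=O)Oc2cc(O)cc(O)c21
F5 | step 17 | β-hydroxysilane from 24 (tertiary alcohol bearing CH2SiMe3) | C=C(C)CC[C@H](C[C@@]1(CC=C(C)C)C(=O)C([C@@H](CCC)CC(=O)O)=C(O)C2=C1O[C@H](C)[C@H](C)C2=O)C(C)(O)C[Si](C)(C)C
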